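## Retrosynthetic overview

1. The 12-membered dilactone is opened at the ring B aryl–C(=O) bond: the last ring closure is a palladium-catalysed carbonylative macrolactonisation of a ring B aryl iodide onto the side-chain 2-OH of the ring A half (retention). Ring A is the trioxygenated arene, ring B the tetraoxygenated one.
2. The other ester is made first by an intermolecular Mitsunobu coupling of the ring A benzoic acid with the ring B alcohol (inversion, 2S to 2R).
3. Both halves come from one arylboronic acid and the two enantiomers of 2-(triethylsilyloxy)propanal by a new rhodium-catalysed anti-selective aldehyde arylation, which forms the aryl–C bonds and sets both benzylic centres.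
4. The two equivalent ring positions next to the side chain are iodinated; iodine–magnesium exchange then gives the extra phenol of ring B or the carboxyl of ring A, and the remaining iodide is the carbonylation handle.
5. The boronic acid comes from iridium-catalysed C–H borylation of 2-methoxy-1,3-bis(methoxymethoxy)benzene (from resorcinol); the aldehydes come from methyl (S)- and (R)-lactate. Both arenes are present from the start; the only ring formed is the macrocycle, last.

Assumption: the diene ligand of step 7 is taken as the enantiomer that screening shows to be the matched partner of the (S)-aldehyde (its mirror image then matches the (R)-aldehyde in step 15).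

## Route

Step 1
Reactants: 1 resorcinol
Product: 2 1,3-bis(methoxymethoxy)benzene
Conditions: NaH, MOMCl, DMF, 0 °C to rt
Reagents that add atoms: chloromethyl methyl ether, COCCl
Why: Williamson-type O-alkylation of the bis-phenoxide gives the bis-MOM ether, which is both protecting group and ortho-directing group.

Step 2
Reactants: 2 1,3-bis(methoxymethoxy)benzene
Product: 5 2,6-bis(methoxymethoxy)phenol, via aryllithium 3 (not isolated), via lithium aryltrimethoxyborate 4 (not isolated)
Conditions: n-BuLi, THF, 0 °C to rt; B(OMe)3, –78 °C to rt; 30% H2O2, 0 °C to rt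
Reagents that add atoms: hydrogen peroxide, OO
Why: Directed ortho-metalation at the carbon flanked by both OMOM groups, borate formation and boronate oxidation install the central oxygen.

Step 3
Reactants: 5 2,6-bis(methoxymethoxy)phenol
Product: 6 2-methoxy-1,3-bis(methoxymethoxy)benzene
Conditions: MeI, K2CO3, acetone, reflux
Reagents that add atoms: iodomethane, CI
Why: Williamson O-methylation of the only free phenol fixes the methyl ether that stays in the target.

Step 4
Reactants: 6 2-methoxy-1,3-bis(methoxymethoxy)benzene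
Product: 8 [4-methoxy-3,5-bis(methoxymethoxy)phenyl]boronic acid, via aryl pinacolboronate 7 (not isolated)
Conditions: [Ir(OMe)(cod)]2 (1.5 mol%), 4,4'-di-tert-butyl-2,2'-bipyridine (3 mol%), B2pin2 (1.0 equiv), THF, 80 °C; then NaIO4, NH4OAc, acetone/H2O, rt
Reagents that add atoms: bis(pinacolato)diboron, CC1(C)OB(OC1(C)C)B1OC(C)(C)C(C)(C)O1; water, O
Why: Sterically controlled iridium-catalysed aromatic C–H borylation reacts only at the C–H flanked by two hydrogens (para to OMe), and one-pot periodate cleavage of the pinacol ester gives the free boronic acid.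

Step 5
Reactants: 9 methyl (S)-lactate
Product: 10 methyl (S)-2-(triethylsilyloxy)propanoate
Conditions: TESCl, imidazole, CH2Cl2, 0 °C to rt
Reagents that add atoms: chlorotriethylsilane, CC[Si](Cl)(CC)CC
Why: Standard silylation of the secondary alcohol; the stereocentre is not touched.

Step 6
Reactants: 10 methyl (S)-2-(triethylsilyloxy)propanoate
Product: 11 (S)-2-(triethylsilyloxy)propanal
Conditions: i-Bu2AlH (1.1 equiv), CH2Cl2, –78 °C; MeOH, aq KNaC4H4O6; used crude at once
Reagents that add atoms: none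
Why: Partial ester reduction at –78 °C stops at the aluminium hemiacetal, which gives the aldehyde on work-up without α-epimerisation.

Step 7
Reactants: 8 [4-methoxy-3,5-bis(methoxymethoxy)phenyl]boronic acid (1.3 equiv); 11 (S)-2-(triethylsilyloxy)propanal
Product: 12 (1R,2S)-1-[4-methoxy-3,5-bis(methoxymethoxy)phenyl]-2-(triethylsilyloxy)propan-1-ol
Conditions: [RhCl(C2H4)2]2 (2.5 mol%), 2,5-diphenylbicyclo[2.2.2]octa-2,5-diene (5.5 mol%, whichever enantiomer is matched to 11), KOH (6 mol%), dioxane/H2O 10:1, 30 °C, slow addition of 11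
Reagents that add atoms: none
Why: Proposed new method: a hydroxo complex of monovalent rhodium with the chiral diene transmetalates the boronic acid to an aryl–rhodium species that inserts the aldehyde C=O through a four-membered transition state; the α-silyloxy group enforces polar Felkin–Anh attack (C–OSi anti to the incoming aryl) and the diene shields the same carbonyl face, so substrate and catalyst are matched for the anti (1R,2S) alcohol under near-neutral conditions that avoid α-epimerisation and silyl migration. The closest known reaction type is the rhodium- or ruthenium-catalysed enantioselective 1,2-addition of arylboronic acids to achiral aldehydes, which has not been shown as a ligand-reinforced diastereoselective arylation of an α-silyloxy aldehyde.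

Step 8
Reactants: 12 (1R,2S)-1-[4-methoxy-3,5-bis(methoxymethoxy)phenyl]-2-(triethylsilyloxy)propan-1-ol
Product: 13 (1R,2S)-1-(tert-butyldimethylsilyloxy)-1-[4-methoxy-3,5-bis(methoxymethoxy)phenyl]-2-(triethylsilyloxy)propane
Conditions: TBSOTf, 2,6-lutidine, CH2Cl2, –78 to –20 °C
Reagents that add atoms: tert-butyldimethylsilyl trifluoromethanesulfonate, CC(C)(C)[Si](C)(C)OS(=O)(=O)C(F)(F)F
Why: Silylation of the benzylic alcohol gives a robust ether that differs in lability from the TES ether, so the two side-chain oxygens stay distinguished.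

Step 9
Reactants: 13 (1R,2S)-1-(tert-butyldimethylsilyloxy)-1-[4-methoxy-3,5-bis(methoxymethoxy)phenyl]-2-(triethylsilyloxy)propane
Product: 14 (1R,2S)-1-(tert-butyldimethylsilyloxy)-1-[2,6-diiodo-4-methoxy-3,5-bis(methoxymethoxy)phenyl]-2-(triethylsilyloxy)propane
Conditions: NIS (2.4 equiv), TFA (5 mol%), MeCN, 0 °C to rt, dark
Reagents that add atoms: N-iodosuccinimide, O=C1CCC(=O)N1I
Why: Electrophilic aromatic iodination takes both free ring positions, each ortho and para to an OMOM group.

Step 10
Reactants: 14 (1R,2S)-1-(tert-butyldimethylsilyloxy)-1-[2,6-diiodo-4-methoxy-3,5-bis(methoxymethoxy)phenyl]-2-(triethylsilyloxy)propane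
Product: 17 3-iodo-5-methoxy-4,6-bis(methoxymethoxy)-2-[(1R,2S)-1-(tert-butyldimethylsilyloxy)-2-(triethylsilyloxy)propyl]phenol, via arylmagnesium chloride 15 (not isolated), via chloromagnesium aryltrimethoxyborate 16 (not isolated)
Conditions: i-PrMgCl·LiCl (1.05 equiv), THF, –40 °C; B(OMe)3, –40 to 0 °C; 30% H2O2, 0 °C
Reagents that add atoms: hydrogen peroxide, OO
Why: Mono iodine–magnesium exchange (the two iodines are equivalent and the first Grignard suppresses a second exchange), borate formation and boronate oxidation turn one C–I into the fourth ring oxygen; magnesium at low temperature avoids silyl migration to carbon.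

Step 11
Reactants: 17 3-iodo-5-methoxy-4,6-bis(methoxymethoxy)-2-[(1R,2S)-1-(tert-butyldimethylsilyloxy)-2-(triethylsilyloxy)propyl]phenol
Product: 18 (1R,2S)-1-(tert-butyldimethylsilyloxy)-1-[2-iodo-4-methoxy-3,5,6-tris(methoxymethoxy)phenyl]-2-(triethylsilyloxy)propane
Conditions: NaH, MOMCl, DMF, 0 °C
Reagents that add atoms: chloromethyl methyl ether, COCCl
Why: Williamson-type O-alkylation of the new phenoxide completes the ring B substitution pattern.

Step 12
Reactants: 18 (1R,2S)-1-(tert-butyldimethylsilyloxy)-1-[2-iodo-4-methoxy-3,5,6-tris(methoxymethoxy)phenyl]-2-(triethylsilyloxy)propane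
Product: 19 (1R,2S)-1-(tert-butyldimethylsilyloxy)-1-[2-iodo-4-methoxy-3,5,6-tris(methoxymethoxy)phenyl]propan-2-ol
Conditions: PPTS (0.2 equiv), MeOH/CH2Cl2 1:1, 0 °C to rt
Reagents that add atoms: none
Why: Acid-catalysed methanolysis removes the secondary TES ether selectively, leaving the hindered benzylic TBS ether and the aryl MOM ethers.

Step 13
Reactants: 20 methyl (R)-lactate
Product: 21 methyl (R)-2-(triethylsilyloxy)propanoate
Conditions: TESCl, imidazole, CH2Cl2, 0 °C to rt
Reagents that add atoms: chlorotriethylsilane, CC[Si](Cl)(CC)CC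
Why: Standard silylation of the secondary alcohol; the stereocentre is not touched.

Step 14
Reactants: 21 methyl (R)-2-(triethylsilyloxy)propanoate
Product: 22 (R)-2-(triethylsilyloxy)propanal
Conditions: i-Bu2AlH (1.1 equiv), CH2Cl2, –78 °C; MeOH, aq KNaC4H4O6; used crude at once
Reagents that add atoms: none
Why: Partial ester reduction through the stable aluminium hemiacetal gives the aldehyde without α-epimerisation.

Step 15
Reactants: 8 [4-methoxy-3,5-bis(methoxymethoxy)phenyl]boronic acid (1.3 equiv); 22 (R)-2-(triethylsilyloxy)propanal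
Product: 23 (1S,2R)-1-[4-methoxy-3,5-bis(methoxymethoxy)phenyl]-2-(triethylsilyloxy)propan-1-ol
Conditions: [RhCl(C2H4)2]2 (2.5 mol%), 2,5-diphenylbicyclo[2.2.2]octa-2,5-diene (5.5 mol%, whichever enantiomer is matched to 22), KOH (6 mol%), dioxane/H2O 10:1, 30 °C, slow addition of 22
Reagents that add atoms: none
Why: Proposed new method: the mirror image of step 7, in which the aryl–rhodium species formed by transmetalation inserts the aldehyde with polar Felkin–Anh control reinforced by the enantiomeric diene, giving the anti (1S,2R) alcohol. The closest known reaction type is the rhodium- or ruthenium-catalysed enantioselective 1,2-addition of arylboronic acids to achiral aldehydes.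

Step 16
Reactants: 23 (1S,2R)-1-[4-methoxy-3,5-bis(methoxymethoxy)phenyl]-2-(triethylsilyloxy)propan-1-ol
Product: 24 (1S,2R)-1-(tert-butyldimethylsilyloxy)-1-[4-methoxy-3,5-bis(methoxymethoxy)phenyl]-2-(triethylsilyloxy)propane
Conditions: TBSOTf, 2,6-lutidine, CH2Cl2, –78 to –20 °C
Reagents that add atoms: tert-butyldimethylsilyl trifluoromethanesulfonate, CC(C)(C)[Si](C)(C)OS(=O)(=O)C(F)(F)F
Why: Silylation of the benzylic alcohol, as in step 8.

Step 17
Reactants: 24 (1S,2R)-1-(tert-butyldimethylsilyloxy)-1-[4-methoxy-3,5-bis(methoxymethoxy)phenyl]-2-(triethylsilyloxy)propane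
Product: 25 (1S,2R)-1-(tert-butyldimethylsilyloxy)-1-[2-iodo-4-methoxy-3,5-bis(methoxymethoxy)phenyl]-2-(triethylsilyloxy)propane
Conditions: NIS (1.0 equiv), TFA (2 mol%), MeCN, –20 to 0 °C, dark
Reagents that add atoms: N-iodosuccinimide, O=C1CCC(=O)N1I
Why: Electrophilic aromatic mono-iodination; the two free positions are equivalent and the first iodine slows the second substitution.

Step 18
Reactants: 25 (1S,2R)-1-(tert-butyldimethylsilyloxy)-1-[2-iodo-4-methoxy-3,5-bis(methoxymethoxy)phenyl]-2-(triethylsilyloxy)propane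
Product: 27 3-methoxy-2,4-bis(methoxymethoxy)-6-[(1S,2R)-1-(tert-butyldimethylsilyloxy)-2-(triethylsilyloxy)propyl]benzoic acid, via arylmagnesium chloride 26 (not isolated)
Conditions: i-PrMgCl·LiCl (1.2 equiv), THF, –20 °C; CO2 (gas), –40 °C to rt; aq NaH2PO4 (pH 5)
Reagents that add atoms: carbon dioxide, O=C=O
Why: Iodine–magnesium exchange followed by Grignard carboxylation installs the ring A carboxyl between the OMOM group and the side chain.

Step 19
Reactants: 27 3-methoxy-2,4-bis(methoxymethoxy)-6-[(1S,2R)-1-(tert-butyldimethylsilyloxy)-2-(triethylsilyloxy)propyl]benzoic acid (1.2 equiv); 19 (1R,2S)-1-(tert-butyldimethylsilyloxy)-1-[2-iodo-4-methoxy-3,5,6-tris(methoxymethoxy)phenyl]propan-2-ol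
Product: 28 (1R,2R)-1-(tert-butyldimethylsilyloxy)-1-[2-iodo-4-methoxy-3,5,6-tris(methoxymethoxy)phenyl]propan-2-yl 3-methoxy-2,4-bis(methoxymethoxy)-6-[(1S,2R)-1-(tert-butyldimethylsilyloxy)-2-(triethylsilyloxy)propyl]benzoate
Conditions: PPh3 (2 equiv), DIAD (2 equiv), toluene, 0 °C to rt
Reagents that add atoms: none
Why: Mitsunobu esterification, in which the hindered benzoate is the nucleophile and so no attack at its shielded carbonyl is needed; SN2 displacement of the alkoxyphosphonium inverts the carbinol carbon from 2S to the 2R configuration of the target.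

Step 20
Reactants: 28 (1R,2R)-1-(tert-butyldimethylsilyloxy)-1-[2-iodo-4-methoxy-3,5,6-tris(methoxymethoxy)phenyl]propan-2-yl 3-methoxy-2,4-bis(methoxymethoxy)-6-[(1S,2R)-1-(tert-butyldimethylsilyloxy)-2-(triethylsilyloxy)propyl]benzoate
Product: 29 (1R,2R)-1-(tert-butyldimethylsilyloxy)-1-[2-iodo-4-methoxy-3,5,6-tris(methoxymethoxy)phenyl]propan-2-yl 6-[(1S,2R)-1-(tert-butyldimethylsilyloxy)-2-hydroxypropyl]-3-methoxy-2,4-bis(methoxymethoxy)benzoate
Conditions: HF·pyridine, pyridine, THF, 0 °C; used directly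
Reagents that add atoms: none
Why: Buffered fluoride desilylation removes the TES ether selectively over the two hindered TBS ethers, and the non-basic medium keeps the freed hydroxyl from translactonising onto the neighbouring hindered ester.

Step 21
Reactants: 29 (1R,2R)-1-(tert-butyldimethylsilyloxy)-1-[2-iodo-4-methoxy-3,5,6-tris(methoxymethoxy)phenyl]propan-2-yl 6-[(1S,2R)-1-(tert-butyldimethylsilyloxy)-2-hydroxypropyl]-3-methoxy-2,4-bis(methoxymethoxy)benzoate
Product: 30 protected macrodiolide (the target with all five phenols as MOM ethers and both benzylic hydroxyls as TBS ethers)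
Conditions: Pd(OAc)2 (10 mol%), Xantphos (12 mol%), CO (1 atm), i-Pr2NEt (3 equiv), toluene, 80 °C, syringe-pump addition of 29 to 2 mM
Reagents that add atoms: carbon monoxide, [C-]#[O+]
Why: Palladium-catalysed alkoxycarbonylation run as a carbonylative macrolactonisation: zerovalent palladium adds oxidatively to the aryl iodide, CO inserts to give the aroyl–palladium species, and the secondary alcohol captures it intramolecularly with retention at carbon, forming the ring B aryl–C(=O) bond and the 12-membered ring without a tetrahedral attack on a preformed hindered acid.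

Step 22
Reactants: 30 protected macrodiolide
Product: 31 CNP0086623.1 (target)
Conditions: HCl (1.25 M in MeOH), THF, 0 to 30 °C
Reagents that add atoms: none
Why: Acid-catalysed acetal exchange removes the five aryl MOM ethers and acid methanolysis removes the two TBS ethers in one operation, avoiding the basic conditions that would let a benzylic hydroxyl close a phthalide onto the neighbouring ester.

## Compound list

1 | resorcinol | Oc1cccc(O)c1 | starting material
2 | 1,3-bis(methoxymethoxy)benzene | COCOc1cccc(OCOC)c1 | intermediate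
3 | [2,6-bis(methoxymethoxy)phenyl]lithium | [Li]c1c(OCOC)cccc1OCOC | intermediate
4 | lithium [2,6-bis(methoxymethoxy)phenyl]trimethoxyborate | [Li+].CO[B-](OC)(OC)c1c(OCOC)cccc1OCOC | intermediate
5 | 2,6-bis(methoxymethoxy)phenol | COCOc1cccc(OCOC)c1O | intermediate
6 | 2-methoxy-1,3-bis(methoxymethoxy)benzene | COCOc1cccc(OCOC)c1OC | intermediate
7 | 2-[4-methoxy-3,5-bis(methoxymethoxy)phenyl]-4,4,5,5-tetramethyl-1,3,2-dioxaborolane | COCOc1cc(cc(OCOC)c1OC)B1OC(C)(C)C(C)(C)O1 | intermediate
8 | [4-methoxy-3,5-bis(methoxymethoxy)phenyl]boronic acid | COCOc1cc(cc(OCOC)c1OC)B(O)O | intermediate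
9 | methyl (S)-lactate | C[C@H](O)C(=O)OC | starting material
10 | methyl (S)-2-(triethylsilyloxy)propanoate | C[C@H](O[Si](CC)(CC)CC)C(=O)OC | intermediate
11 | (S)-2-(triethylsilyloxy)propanal | C[C@H](O[Si](CC)(CC)CC)C=O | intermediate
12 | (1R,2S)-1-[4-methoxy-3,5-bis(methoxymethoxy)phenyl]-2-(triethylsilyloxy)propan-1-ol | C[C@H](O[Si](CC)(CC)CC)[C@H](O)c1cc(OCOC)c(OC)c(OCOC)c1 | intermediate
13 | (1R,2S)-1-(tert-butyldimethylsilyloxy)-1-[4-methoxy-3,5-bis(methoxymethoxy)phenyl]-2-(triethylsilyloxy)propane | C[C@H](O[Si](CC)(CC)CC)[C@H](O[Si](C)(C)C(C)(C)C)c1cc(OCOC)c(OC)c(OCOC)c1 | intermediate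
14 | (1R,2S)-1-(tert-butyldimethylsilyloxy)-1-[2,6-diiodo-4-methoxy-3,5-bis(methoxymethoxy)phenyl]-2-(triethylsilyloxy)propane | C[C@H](O[Si](CC)(CC)CC)[C@H](O[Si](C)(C)C(C)(C)C)c1c(I)c(OCOC)c(OC)c(OCOC)c1I | intermediate
15 | arylmagnesium chloride from 14 (one iodine replaced by MgCl) | C[C@H](O[Si](CC)(CC)CC)[C@H](O[Si](C)(C)C(C)(C)C)c1c(I)c(OCOC)c(OC)c(OCOC)c1[Mg]Cl | intermediate
16 | chloromagnesium aryl(trimethoxy)borate from 15 | C[C@H](O[Si](CC)(CC)CC)[C@H](O[Si](C)(C)C(C)(C)C)c1c(I)c(OCOC)c(OC)c(OCOC)c1[B-](OC)(OC)OC.[Mg+]Cl | intermediate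
17 | 3-iodo-5-methoxy-4,6-bis(methoxymethoxy)-2-[(1R,2S)-1-(tert-butyldimethylsilyloxy)-2-(triethylsilyloxy)propyl]phenol | C[C@H](O[Si](CC)(CC)CC)[C@H](O[Si](C)(C)C(C)(C)C)c1c(I)c(OCOC)c(OC)c(OCOC)c1O | intermediate
18 | (1R,2S)-1-(tert-butyldimethylsilyloxy)-1-[2-iodo-4-methoxy-3,5,6-tris(methoxymethoxy)phenyl]-2-(triethylsilyloxy)propane | C[C@H](O[Si](CC)(CC)CC)[C@H](O[Si](C)(C)C(C)(C)C)c1c(I)c(OCOC)c(OC)c(OCOC)c1OCOC | intermediate
19 | (1R,2S)-1-(tert-butyldimethylsilyloxy)-1-[2-iodo-4-methoxy-3,5,6-tris(methoxymethoxy)phenyl]propan-2-ol | C[C@H](O)[C@H](O[Si](C)(C)C(C)(C)C)c1c(I)c(OCOC)c(OC)c(OCOC)c1OCOC | intermediate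
20 | methyl (R)-lactate | C[C@@H](O)C(=O)OC | starting material
21 | methyl (R)-2-(triethylsilyloxy)propanoate | C[C@@H](O[Si](CC)(CC)CC)C(=O)OC | intermediate
22 | (R)-2-(triethylsilyloxy)propanal | C[C@@H](O[Si](CC)(CC)CC)C=O | intermediate
23 | (1S,2R)-1-[4-methoxy-3,5-bis(methoxymethoxy)phenyl]-2-(triethylsilyloxy)propan-1-ol | C[C@@H](O[Si](CC)(CC)CC)[C@@H](O)c1cc(OCOC)c(OC)c(OCOC)c1 | intermediate
24 | (1S,2R)-1-(tert-butyldimethylsilyloxy)-1-[4-methoxy-3,5-bis(methoxymethoxy)phenyl]-2-(triethylsilyloxy)propane | C[C@@H](O[Si](CC)(CC)CC)[C@@H](O[Si](C)(C)C(C)(C)C)c1cc(OCOC)c(OC)c(OCOC)c1 | intermediate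
25 | (1S,2R)-1-(tert-butyldimethylsilyloxy)-1-[2-iodo-4-methoxy-3,5-bis(methoxymethoxy)phenyl]-2-(triethylsilyloxy)propane | C[C@@H](O[Si](CC)(CC)CC)[C@@H](O[Si](C)(C)C(C)(C)C)c1cc(OCOC)c(OC)c(OCOC)c1I | intermediate
26 | arylmagnesium chloride from 25 (iodine replaced by MgCl) | C[C@@H](O[Si](CC)(CC)CC)[C@@H](O[Si](C)(C)C(C)(C)C)c1cc(OCOC)c(OC)c(OCOC)c1[Mg]Cl | intermediate
27 | 3-methoxy-2,4-bis(methoxymethoxy)-6-[(1S,2R)-1-(tert-butyldimethylsilyloxy)-2-(triethylsilyloxy)propyl]benzoic acid | C[C@@H](O[Si](CC)(CC)CC)[C@@H](O[Si](C)(C)C(C)(C)C)c1cc(OCOC)c(OC)c(OCOC)c1C(=O)O | intermediate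
28 | (1R,2R)-1-(tert-butyldimethylsilyloxy)-1-[2-iodo-4-methoxy-3,5,6-tris(methoxymethoxy)phenyl]propan-2-yl 3-methoxy-2,4-bis(methoxymethoxy)-6-[(1S,2R)-1-(tert-butyldimethylsilyloxy)-2-(triethylsilyloxy)propyl]benzoate | C[C@@H](OC(=O)c1c(OCOC)c(OC)c(OCOC)cc1[C@H](O[Si](C)(C)C(C)(C)C)[C@@H](C)O[Si](CC)(CC)CC)[C@H](O[Si](C)(C)C(C)(C)C)c1c(I)c(OCOC)c(OC)c(OCOC)c1OCOC | intermediate
29 | (1R,2R)-1-(tert-butyldimethylsilyloxy)-1-[2-iodo-4-methoxy-3,5,6-tris(methoxymethoxy)phenyl]propan-2-yl 6-[(1S,2R)-1-(tert-butyldimethylsilyloxy)-2-hydroxypropyl]-3-methoxy-2,4-bis(methoxymethoxy)benzoate | C[C@@H](OC(=O)c1c(OCOC)c(OC)c(OCOC)cc1[C@H](O[Si](C)(C)C(C)(C)C)[C@@H](C)O)[C@H](O[Si](C)(C)C(C)(C)C)c1c(I)c(OCOC)c(OC)c(OCOC)c1OCOC | intermediate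
30 | protected macrodiolide: the target with all five phenols as methoxymethyl ethers and both benzylic hydroxyls as tert-butyldimethylsilyl ethers | COc1c(OCOC)cc2c(c1OCOC)C(=O)O[C@H](C)[C@H](O[Si](C)(C)C(C)(C)C)c1c(OCOC)c(OCOC)c(OC)c(OCOC)c1C(=O)O[C@H](C)[C@H]2O[Si](C)(C)C(C)(C)C | intermediate
31 | CNP0086623.1: the 12-membered dilactone in which the carboxyl of 2,4-dihydroxy-3-methoxy-6-[(1S,2R)-1,2-dihydroxypropyl]benzoic acid (ring A unit) acylates the 2-oxygen of the side chain of 2,4,5-trihydroxy-3-methoxy-6-[(1R,2R)-1,2-dihydroxypropyl]benzoic acid (ring B unit) and the ring B carboxyl acylates the 2-oxygen of the ring A side chain | COc1c(O)cc2c(c1O)C(=O)O[C@H](C)[C@H](O)c1c(O)c(O)c(OC)c(O)c1C(=O)O[C@H](C)[C@H]2O | target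

## Step count and risks

Total step count: 22. Longest linear sequence: 14 steps (steps 1–4, 7–12 and 19–22; 1 → 2 → 5 → 6 → 8 → 12 → 13 → 14 → 17 → 18 → 19 → 28 → 29 → 30 → 31), which is 0.64 of the total.

**Steps 7 and 15 (new rhodium-catalysed anti-selective arylation).** The risks are low turnover with the α-branched aldehyde, a low diastereomer ratio, α-epimerisation and silyl migration. The fallback uses known chemistry and sets out from boronic acid 8. Iododeboronation with NaI and TsNClNa in aqueous THF gives 5-iodo-2-methoxy-1,3-bis(methoxymethoxy)benzene F1. Iodine–lithium exchange with n-BuLi in THF at –78 °C gives [4-methoxy-3,5-bis(methoxymethoxy)phenyl]lithium F2. F2 is added at –78 °C to aldehyde 11 (or, for the other half, to aldehyde 22) under substrate-only Felkin–Anh control; the anti adduct is expected as the major isomer (roughly 4:1 to 8:1) and is separated by chromatography. The route is rejoined at 12 (or at 23).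

**Step 19 (Mitsunobu coupling of a hindered acid with a β-branched secondary alcohol).** The risks are slow SN2 displacement and elimination. The fallback sets out from alcohol 19 and acid 27 and replaces the redox condensation by a preformed leaving group and a naked carboxylate. Alcohol 19 with ClCH2SO2Cl and pyridine in CH2Cl2 at 0 °C gives (1R,2S)-1-(tert-butyldimethylsilyloxy)-1-[2-iodo-4-methoxy-3,5,6-tris(methoxymethoxy)phenyl]propan-2-yl chloromethanesulfonate F3. Acid 27 with Cs2CO3 gives cesium 3-methoxy-2,4-bis(methoxymethoxy)-6-[(1S,2R)-1-(tert-butyldimethylsilyloxy)-2-(triethylsilyloxy)propyl]benzoate F4. Displacement of F3 by F4 with 18-crown-6 in toluene at 80 °C proceeds with inversion and rejoins the route at 28.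

**Step 21 (carbonylative macrolactonisation).** The risks are slow intramolecular capture of the hindered aroyl–palladium species, hydrodeiodination and translactonisation of 29 on heating with base. The fallback sets out from 28 and changes the ring closure to a classical seco-acid lactonisation. Hydroxycarbonylation of 28 (Pd(OAc)2, Xantphos, CO 1 atm, H2O, Et3N, dioxane, 80 °C) gives 2-{[(1R,2R)-1-(tert-butyldimethylsilyloxy)-2-(aroyloxy)propyl]}-6-carboxy seco acid with the TES ether intact F5. HF·pyridine in THF at 0 °C gives the seco hydroxy acid F6. High-dilution Mukaiyama macrolactonisation of F6 (2-chloro-1-methylpyridinium iodide, Et3N, MeCN, 60 °C) rejoins the route at 30.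

Further compounds
F1 | step 7 | 5-iodo-2-methoxy-1,3-bis(methoxymethoxy)benzene | COCOc1cc(I)cc(OCOC)c1OC
F2 | step 7 | [4-methoxy-3,5-bis(methoxymethoxy)phenyl]lithium | [Li]c1cc(OCOC)c(OC)c(OCOC)c1
F3 | step 19 | (1R,2S)-1-(tert-butyldimethylsilyloxy)-1-[2-iodo-4-methoxy-3,5,6-tris(methoxymethoxy)phenyl]propan-2-yl chloromethanesulfonate | C[C@H](OS(=O)(=O)CCl)[C@H](O[Si](C)(C)C(C)(C)C)c1c(I)c(OCOC)c(OC)c(OCOC)c1OCOC
F4 | step 19 | cesium 3-methoxy-2,4-bis(methoxymethoxy)-6-[(1S,2R)-1-(tert-butyldimethylsilyloxy)-2-(triethylsilyloxy)propyl]benzoate | [Cs+].C[C@@H](O[Si](CC)(CC)CC)[C@@H](O[Si](C)(C)C(C)(C)C)c1cc(OCOC)c(OC)c(OCOC)c1C([O-])=O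
F5 | step 21 | seco acid: compound 28 with the iodine replaced by CO2H (TES ether intact) | C[C@@H](OC(=O)c1c(OCOC)c(OC)c(OCOC)cc1[C@H](O[Si](C)(C)C(C)(C)C)[C@@H](C)O[Si](CC)(CC)CC)[C@H](O[Si](C)(C)C(C)(C)C)c1c(C(=O)O)c(OCOC)c(OC)c(OCOC)c1OCOC
F6 | step 21 | seco hydroxy acid: compound 29 with the iodine replaced by CO2H | C[C@@H](OC(=O)c1c(OCOC)c(OC)c(OCOC)cc1[C@H](O[Si](C)(C)C(C)(C)C)[C@@H](C)O)[C@H](O[Si](C)(C)C(C)(C)C)c1c(C(=O)O)c(OCOC)c(OC)c(OCOC)c1OCOC
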